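**Retrosynthetic overview**

1. The target 27 is an 8β-angeloyloxy-14,15-dihydroxy-germacra-1(10),4,11(13)-trien-12,6α-olide with both ring olefins cis within the ring. The last operations are global desilylation and a Mitsunobu esterification with angelic acid that inverts an 8α-carbinol.
2. Key disconnection C7–C8. The α-methylene-γ-butyrolactone (O–C6–C7–C11(=C13H2)–C12=O) is the allyl-transposed form of a 3-(bromomethyl)butenolide (C13–C11=C7), and C8, bonded to C7, carries oxygen. An intramolecular Nozaki–Hiyama–Kishi allylation of a C8 aldehyde therefore closes the ten-membered carbocycle (C1–C10), sets C7 and C8 and unveils the exocyclic methylene in one operation; the two ring-cis olefins C1=C10 and C4=C5 pre-fold the acyclic chain.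
3. The butenolide (first ring) comes from an enal by catalytic asymmetric alkynylation (sets C6), hydroxyl-directed trans-hydroalumination/iodination and carbonylative lactonisation.
4. Both trisubstituted olefins come from one building block, (Z)-3-iodo-4-silyloxybut-2-en-1-ol (from but-2-yne-1,4-diol), used twice in B-alkyl Suzuki–Miyaura couplings.
5. Order of ring formation: butenolide (step 10), then the ten-membered ring (step 15).

Key step: step 15

Remarks: Germacrane numbering is used for positions (C6 lactone carbinol, C7 ring-fusion carbon bearing C11, C8 ester carbinol, C12 lactone carbonyl, C13 exocyclic methylene, C14 and C15 the hydroxymethyl carbons on C10 and C4). TBS = tert-butyldimethylsilyl, TBDPS = tert-butyldiphenylsilyl, PMB = 4-methoxybenzyl.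

Assumption: (S,S)-ProPhenol is taken to deliver the alkyne to the enal face that gives the (R)-carbinol; if the facial sense is the opposite, (R,R)-ProPhenol is used with no other change.

**Route**

Step 1
Reactants: 1 but-2-yne-1,4-diol
Product: 2 4-(TBDPS-oxy)but-2-yn-1-ol
Conditions: NaH (1 equiv), THF, 0 °C to rt; then TBDPSCl (1 equiv)
Reagents that add atoms: tert-butyl(chloro)diphenylsilane, CC(C)(C)[Si](Cl)(c1ccccc1)c1ccccc1
Why: Monosilylation of the symmetrical diol through its sparingly soluble monosodium alkoxide (O-silylation) should give the mono-ether and leave one hydroxyl as the directing group for step 2.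

Step 2
Reactants: 2 4-(TBDPS-oxy)but-2-yn-1-ol
Product: 4 (Z)-3-iodo-4-(TBDPS-oxy)but-2-en-1-ol, via cyclic alkenylalanate 3 (not isolated)
Conditions: NaAlH2(OCH2CH2OMe)2, THF, 0 °C; then I2, THF, −78 °C
Reagents that add atoms: iodine, II
Why: Alkoxide-directed trans-hydroalumination of the propargylic alcohol puts hydride on the carbon next to the carbinol and aluminium on the distal carbon in a five-membered alanate, and iodinolysis with retention should give the vinyl iodide with iodine cis to the CH2OH carbon, the geometry later needed at both ring olefins.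

Step 3
Reactants: 5 tert-butyldimethyl(vinyloxy)silane; 4 (Z)-3-iodo-4-(TBDPS-oxy)but-2-en-1-ol
Product: 7 (E)-5-(TBS-oxy)-3-[(TBDPS-oxy)methyl]pent-2-en-1-ol, via 9-(2-silyloxyethyl)-9-BBN 6 (not isolated)
Conditions: 9-BBN, THF, 0 °C to rt; then 4, PdCl2(dppf) (5 mol %), AsPh3, Cs2CO3, DMF/H2O, rt
Reagents that add atoms: none
Why: Anti-Markovnikov hydroboration of the silyl enol ether followed by B-alkyl Suzuki–Miyaura coupling (oxidative addition of zerovalent palladium into the C–I bond, transmetalation, reductive elimination) should replace iodine by the C9–C8 unit with retention of olefin geometry, the free allylic hydroxyl being tolerated.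

Step 4
Reactants: 7 (E)-5-(TBS-oxy)-3-[(TBDPS-oxy)methyl]pent-2-en-1-ol
Product: 8 (E)-5-(TBS-oxy)-3-[(TBDPS-oxy)methyl]pent-2-enal
Conditions: MnO2 (excess), CH2Cl2, rt
Reagents that add atoms: none
Why: MnO2 allylic oxidation is neutral and selective for the allylic primary alcohol, so olefin geometry and both silyl ethers should survive.

Step 5
Reactants: 8 (E)-5-(TBS-oxy)-3-[(TBDPS-oxy)methyl]pent-2-enal
Product: 9 (E)-6-(TBS-oxy)-4-[(TBDPS-oxy)methyl]hexa-1,3-diene
Conditions: Ph3PCH3Br, KN(SiMe3)2, THF, −78 to 0 °C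
Reagents that add atoms: methyltriphenylphosphonium bromide, C[P+](c1ccccc1)(c1ccccc1)c1ccccc1.[Br-]
Why: Wittig methylenation of the enal with the non-stabilised ylide should give the 1,3-diene without touching the existing trisubstituted olefin.

Step 6
Reactants: 9 (E)-6-(TBS-oxy)-4-[(TBDPS-oxy)methyl]hexa-1,3-diene; 4 (Z)-3-iodo-4-(TBDPS-oxy)but-2-en-1-ol
Product: 11 (2E,6E)-9-(TBS-oxy)-3,7-bis[(TBDPS-oxy)methyl]nona-2,6-dien-1-ol, via homoallylic 9-alkyl-9-BBN 10 (not isolated)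
Conditions: 9-BBN, THF, 0 °C to rt; then 4, PdCl2(dppf) (5 mol %), AsPh3, Cs2CO3, DMF/H2O, rt
Reagents that add atoms: none
Why: 9-BBN should hydroborate only the terminal CH2 of the monosubstituted diene olefin (the trisubstituted one is too hindered), and B-alkyl Suzuki–Miyaura coupling of the homoallylic borane with a second equivalent of iodide 4 joins C3 to C4 with retention, fixing the C4=C5 geometry.

Step 7
Reactants: 11 (2E,6E)-9-(TBS-oxy)-3,7-bis[(TBDPS-oxy)methyl]nona-2,6-dien-1-ol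
Product: 12 (2E,6E)-9-(TBS-oxy)-3,7-bis[(TBDPS-oxy)methyl]nona-2,6-dienal
Conditions: MnO2 (excess), CH2Cl2, rt
Reagents that add atoms: none
Why: Chemoselective MnO2 allylic oxidation should give the enal (C6 aldehyde) under neutral conditions that do not isomerise the olefins.

Step 8
Reactants: 12 (2E,6E)-9-(TBS-oxy)-3,7-bis[(TBDPS-oxy)methyl]nona-2,6-dienal; 13 1-methoxy-4-[(prop-2-yn-1-yloxy)methyl]benzene
Product: 15 (4R,5E,9E)-12-(TBS-oxy)-6,10-bis[(TBDPS-oxy)methyl]-1-(PMB-oxy)dodeca-5,9-dien-2-yn-4-ol, via alkynyl(methyl)zinc 14 (not isolated)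
Conditions: 13, Me2Zn, (S,S)-ProPhenol (20 mol %), Ph3PO (40 mol %), toluene, 4 °C; then 12
Reagents that add atoms: none
Why: Zinc–ProPhenol-catalysed asymmetric alkynylation, in which the dinuclear zinc catalyst binds the enal and the alkynylzinc and delivers the alkyne to one enantiotopic aldehyde face, should set C6 as R under catalyst control.

Step 9
Reactants: 15 (4R,5E,9E)-12-(TBS-oxy)-6,10-bis[(TBDPS-oxy)methyl]-1-(PMB-oxy)dodeca-5,9-dien-2-yn-4-ol
Product: 17 (2Z,4R,5E,9E)-2-iodo-12-(TBS-oxy)-6,10-bis[(TBDPS-oxy)methyl]-1-(PMB-oxy)dodeca-2,5,9-trien-4-ol, via cyclic alkenylalanate 16 (not isolated)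
Conditions: NaAlH2(OCH2CH2OMe)2, THF, 0 °C; then I2, THF, −78 °C
Reagents that add atoms: iodine, II
Why: Alkoxide-directed trans-hydroalumination of the alkyne (hydride to C7, aluminium to C11) and iodinolysis with retention should give the vinyl iodide with iodine cis to C6, as lactonisation requires; C6 is not touched.

Step 10
Reactants: 17 (2Z,4R,5E,9E)-2-iodo-12-(TBS-oxy)-6,10-bis[(TBDPS-oxy)methyl]-1-(PMB-oxy)dodeca-2,5,9-trien-4-ol
Product: 18 (R)-5-[(1E,5E)-8-(TBS-oxy)-2,6-bis[(TBDPS-oxy)methyl]octa-1,5-dien-1-yl]-3-[(PMB-oxy)methyl]furan-2(5H)-one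
Conditions: PdCl2(PPh3)2 (5 mol %), CO (1 atm), K2CO3, THF, rt
Reagents that add atoms: carbon monoxide, [C-]#[O+]
Why: Palladium-catalysed carbonylative lactonisation (oxidative addition of zerovalent palladium into the C–I bond, CO insertion, capture of the acylpalladium by the cis hydroxyl) should close the butenolide, and the mild heterogeneous base keeps the γ-stereocentre C6 intact.

Step 11
Reactants: 18 (R)-5-[(1E,5E)-8-(TBS-oxy)-2,6-bis[(TBDPS-oxy)methyl]octa-1,5-dien-1-yl]-3-[(PMB-oxy)methyl]furan-2(5H)-one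
Product: 19 (R)-5-[(1E,5E)-8-(TBS-oxy)-2,6-bis[(TBDPS-oxy)methyl]octa-1,5-dien-1-yl]-3-(hydroxymethyl)furan-2(5H)-one
Conditions: DDQ, CH2Cl2/pH 7 buffer, 0 °C to rt
Reagents that add atoms: none
Why: Oxidative PMB cleavage by DDQ (benzylic hydride abstraction, hydrolysis of the oxocarbenium ion) should free only the C13 hydroxyl and leave the silyl ethers and the butenolide untouched.

Step 12
Reactants: 19 (R)-5-[(1E,5E)-8-(TBS-oxy)-2,6-bis[(TBDPS-oxy)methyl]octa-1,5-dien-1-yl]-3-(hydroxymethyl)furan-2(5H)-one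
Product: 20 (R)-3-(bromomethyl)-5-[(1E,5E)-8-(TBS-oxy)-2,6-bis[(TBDPS-oxy)methyl]octa-1,5-dien-1-yl]furan-2(5H)-one
Conditions: CBr4, PPh3, CH2Cl2, 0 °C
Reagents that add atoms: carbon tetrabromide, BrC(Br)(Br)Br
Why: Appel bromination (SN2 displacement of the alkoxyphosphonium ion by bromide) should convert the primary allylic alcohol into the allylic bromide under neutral conditions.

Step 13
Reactants: 20 (R)-3-(bromomethyl)-5-[(1E,5E)-8-(TBS-oxy)-2,6-bis[(TBDPS-oxy)methyl]octa-1,5-dien-1-yl]furan-2(5H)-one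
Product: 21 (R)-3-(bromomethyl)-5-[(1E,5E)-8-hydroxy-2,6-bis[(TBDPS-oxy)methyl]octa-1,5-dien-1-yl]furan-2(5H)-one
Conditions: camphorsulfonic acid (cat.), MeOH/CH2Cl2, 0 °C
Reagents that add atoms: none
Why: Acid-catalysed methanolysis cleaves a primary TBS ether far faster than primary TBDPS ethers, so only the C8 hydroxyl should be released.

Step 14
Reactants: 21 (R)-3-(bromomethyl)-5-[(1E,5E)-8-hydroxy-2,6-bis[(TBDPS-oxy)methyl]octa-1,5-dien-1-yl]furan-2(5H)-one
Product: 22 (R)-3-(bromomethyl)-5-[(1E,5E)-2,6-bis[(TBDPS-oxy)methyl]-8-oxoocta-1,5-dien-1-yl]furan-2(5H)-one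
Conditions: Dess–Martin periodinane, NaHCO3, CH2Cl2, 0 °C to rt; used at once
Reagents that add atoms: none
Why: Buffered Dess–Martin oxidation should give the β,γ-unsaturated C8 aldehyde without moving the C1=C10 olefin into conjugation and without touching the allylic bromide.

Step 15
Reactants: 22 (R)-3-(bromomethyl)-5-[(1E,5E)-2,6-bis[(TBDPS-oxy)methyl]-8-oxoocta-1,5-dien-1-yl]furan-2(5H)-one
Product: 24 (3aR,4S,6E,10E,11aR)-4-hydroxy-6,10-bis[(TBDPS-oxy)methyl]-3-methylene-3a,4,5,8,9,11a-hexahydrocyclodeca[b]furan-2(3H)-one, via allylchromium dichloride 23 (not isolated)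
Conditions: CrCl2 (10 equiv), THF, rt, 22 added by syringe pump (final 2 mM); H2O work-up
Reagents that add atoms: none
Why: Two equivalents of CrCl2 (divalent chromium) reduce the allylic C–Br bond to the trivalent allylchromium 23, which adds through its γ-carbon C7 to the tethered C8 aldehyde in a six-membered chair (Zimmerman–Traxler) transition state with chromium bridging O8 and C13, so that the butenolide olefin C7=C11 becomes the exocyclic C11=C13 methylene; the closest known reaction type is the intramolecular Nozaki–Hiyama–Kishi (Barbier-type) allylation of ω-formyl 2-(bromomethyl)alk-2-enoates and 3-(bromomethyl)butenolides used to close medium and large carbocycles. The ten-membered ring C1–C10 closes by a 10-exo-trig addition to the carbonyl with SE2' (γ) attack at the allyl unit. C7 is controlled by the C6 stereocentre: bonding on the butenolide face opposite to the C5 alkenyl chain gives a staggered ring torsion C5–C6–C7–C8 near 150° (trans fusion, 7R), whereas same-face bonding would need a nearly eclipsed torsion. C8 is controlled by the chair: C9 sits pseudo-equatorial, anti to C11, which also gives a gauche C6–C7–C8–C9 torsion of sign opposite to the neighbouring anti torsion, the pattern that ten-membered rings prefer, so the 8S (8α) carbinol is expected. The step needs γ- over α-attack (secured by the cyclic transition state), ring closure over oligomerisation (high dilution and the two ring-cis olefins C1=C10 and C4=C5 that fold the chain) and the 8α sense at the aldehyde, which is the epimer that step 16 inverts.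

Step 16
Reactants: 24 (3aR,4S,6E,10E,11aR)-4-hydroxy-6,10-bis[(TBDPS-oxy)methyl]-3-methylene-3a,4,5,8,9,11a-hexahydrocyclodeca[b]furan-2(3H)-one; 25 angelic acid [(Z)-2-methylbut-2-enoic acid]
Product: 26 (3aR,4R,6E,10E,11aR)-6,10-bis[(TBDPS-oxy)methyl]-3-methylene-2-oxo-2,3,3a,4,5,8,9,11a-octahydrocyclodeca[b]furan-4-yl (Z)-2-methylbut-2-enoate
Conditions: 25, PPh3, DIAD, toluene, 0 °C to rt
Reagents that add atoms: none
Why: Mitsunobu esterification, in which angelate displaces the C8 oxyphosphonium ion by SN2 with inversion, should set the 8R (8β) ester under neutral conditions that avoid angelate-to-tiglate isomerisation and conjugate addition to the α-methylene lactone.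

Step 17
Reactants: 26 (3aR,4R,6E,10E,11aR)-6,10-bis[(TBDPS-oxy)methyl]-3-methylene-2-oxo-2,3,3a,4,5,8,9,11a-octahydrocyclodeca[b]furan-4-yl (Z)-2-methylbut-2-enoate
Product: 27 (3aR,4R,6E,10E,11aR)-6,10-bis(hydroxymethyl)-3-methylene-2-oxo-2,3,3a,4,5,8,9,11a-octahydrocyclodeca[b]furan-4-yl (Z)-2-methylbut-2-enoate
Conditions: HF·pyridine, THF/pyridine, 0 °C to rt
Reagents that add atoms: none
Why: Fluoride-mediated desilylation under buffered acidic conditions should remove both TBDPS ethers while the angelate, the α-methylene lactone and the three stereocentres are left untouched.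

**Compound list**

1 | but-2-yne-1,4-diol | OCC#CCO | starting material
2 | 4-(TBDPS-oxy)but-2-yn-1-ol | OCC#CCO[Si](c1ccccc1)(c1ccccc1)C(C)(C)C | intermediate
3 | sodium cyclic alkenylalanate of 2 (five-membered O–Al–C=C–C ring, Al on the carbon bearing CH2OTBDPS, two 2-methoxyethoxy ligands) | [Na+].COCCO[Al-]1(OCCOC)OCC=C1CO[Si](c1ccccc1)(c1ccccc1)C(C)(C)C | intermediate (not isolated)
4 | (Z)-3-iodo-4-(TBDPS-oxy)but-2-en-1-ol | OC/C=C(\I)CO[Si](c1ccccc1)(c1ccccc1)C(C)(C)C | intermediate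
5 | tert-butyldimethyl(vinyloxy)silane | C=CO[Si](C)(C)C(C)(C)C | starting material
6 | 9-[2-(TBS-oxy)ethyl]-9-borabicyclo[3.3.1]nonane | CC(C)(C)[Si](C)(C)OCCB1C2CCCC1CCC2 | intermediate (not isolated)
7 | (E)-5-(TBS-oxy)-3-[(TBDPS-oxy)methyl]pent-2-en-1-ol | OC/C=C(\CCO[Si](C)(C)C(C)(C)C)CO[Si](c1ccccc1)(c1ccccc1)C(C)(C)C | intermediate
8 | (E)-5-(TBS-oxy)-3-[(TBDPS-oxy)methyl]pent-2-enal | O=C/C=C(\CCO[Si](C)(C)C(C)(C)C)CO[Si](c1ccccc1)(c1ccccc1)C(C)(C)C | intermediate
9 | (E)-6-(TBS-oxy)-4-[(TBDPS-oxy)methyl]hexa-1,3-diene | C=C/C=C(\CCO[Si](C)(C)C(C)(C)C)CO[Si](c1ccccc1)(c1ccccc1)C(C)(C)C | intermediate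
10 | 9-[(E)-6-(TBS-oxy)-4-[(TBDPS-oxy)methyl]hex-3-en-1-yl]-9-borabicyclo[3.3.1]nonane | C(CB1C2CCCC1CCC2)/C=C(\CCO[Si](C)(C)C(C)(C)C)CO[Si](c1ccccc1)(c1ccccc1)C(C)(C)C | intermediate (not isolated)
11 | (2E,6E)-9-(TBS-oxy)-3,7-bis[(TBDPS-oxy)methyl]nona-2,6-dien-1-ol | OC/C=C(\CC/C=C(\CCO[Si](C)(C)C(C)(C)C)CO[Si](c1ccccc1)(c1ccccc1)C(C)(C)C)CO[Si](c1ccccc1)(c1ccccc1)C(C)(C)C | intermediate
12 | (2E,6E)-9-(TBS-oxy)-3,7-bis[(TBDPS-oxy)methyl]nona-2,6-dienal | O=C/C=C(\CC/C=C(\CCO[Si](C)(C)C(C)(C)C)CO[Si](c1ccccc1)(c1ccccc1)C(C)(C)C)CO[Si](c1ccccc1)(c1ccccc1)C(C)(C)C | intermediate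
13 | 1-methoxy-4-[(prop-2-yn-1-yloxy)methyl]benzene (PMB propargyl ether) | C#CCOCc1ccc(OC)cc1 | starting material
14 | methyl[3-(PMB-oxy)prop-1-yn-1-yl]zinc | C[Zn]C#CCOCc1ccc(OC)cc1 | intermediate (not isolated)
15 | (4R,5E,9E)-12-(TBS-oxy)-6,10-bis[(TBDPS-oxy)methyl]-1-(PMB-oxy)dodeca-5,9-dien-2-yn-4-ol | O[C@@H](C#CCOCc1ccc(OC)cc1)/C=C(\CC/C=C(\CCO[Si](C)(C)C(C)(C)C)CO[Si](c1ccccc1)(c1ccccc1)C(C)(C)C)CO[Si](c1ccccc1)(c1ccccc1)C(C)(C)C | intermediate
16 | sodium cyclic alkenylalanate of 15 (five-membered O–Al–C11=C7–C6 ring, two 2-methoxyethoxy ligands) | [Na+].COCCO[Al-]1(OCCOC)O[C@@H](C=C1COCc2ccc(OC)cc2)/C=C(\CC/C=C(\CCO[Si](C)(C)C(C)(C)C)CO[Si](c2ccccc2)(c2ccccc2)C(C)(C)C)CO[Si](c2ccccc2)(c2ccccc2)C(C)(C)C | intermediate (not isolated)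
17 | (2Z,4R,5E,9E)-2-iodo-12-(TBS-oxy)-6,10-bis[(TBDPS-oxy)methyl]-1-(PMB-oxy)dodeca-2,5,9-trien-4-ol | O[C@@H](/C=C(\I)COCc1ccc(OC)cc1)/C=C(\CC/C=C(\CCO[Si](C)(C)C(C)(C)C)CO[Si](c1ccccc1)(c1ccccc1)C(C)(C)C)CO[Si](c1ccccc1)(c1ccccc1)C(C)(C)C | intermediate
18 | (R)-5-[(1E,5E)-8-(TBS-oxy)-2,6-bis[(TBDPS-oxy)methyl]octa-1,5-dien-1-yl]-3-[(PMB-oxy)methyl]furan-2(5H)-one | O=C1O[C@H](/C=C(\CC/C=C(\CCO[Si](C)(C)C(C)(C)C)CO[Si](c2ccccc2)(c2ccccc2)C(C)(C)C)CO[Si](c2ccccc2)(c2ccccc2)C(C)(C)C)C=C1COCc2ccc(OC)cc2 | intermediate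
19 | (R)-5-[(1E,5E)-8-(TBS-oxy)-2,6-bis[(TBDPS-oxy)methyl]octa-1,5-dien-1-yl]-3-(hydroxymethyl)furan-2(5H)-one | O=C1O[C@H](/C=C(\CC/C=C(\CCO[Si](C)(C)C(C)(C)C)CO[Si](c2ccccc2)(c2ccccc2)C(C)(C)C)CO[Si](c2ccccc2)(c2ccccc2)C(C)(C)C)C=C1CO | intermediate
20 | (R)-3-(bromomethyl)-5-[(1E,5E)-8-(TBS-oxy)-2,6-bis[(TBDPS-oxy)methyl]octa-1,5-dien-1-yl]furan-2(5H)-one | O=C1O[C@H](/C=C(\CC/C=C(\CCO[Si](C)(C)C(C)(C)C)CO[Si](c2ccccc2)(c2ccccc2)C(C)(C)C)CO[Si](c2ccccc2)(c2ccccc2)C(C)(C)C)C=C1CBr | intermediate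
21 | (R)-3-(bromomethyl)-5-[(1E,5E)-8-hydroxy-2,6-bis[(TBDPS-oxy)methyl]octa-1,5-dien-1-yl]furan-2(5H)-one | O=C1O[C@H](/C=C(\CC/C=C(\CCO)CO[Si](c2ccccc2)(c2ccccc2)C(C)(C)C)CO[Si](c2ccccc2)(c2ccccc2)C(C)(C)C)C=C1CBr | intermediate
22 | (R)-3-(bromomethyl)-5-[(1E,5E)-2,6-bis[(TBDPS-oxy)methyl]-8-oxoocta-1,5-dien-1-yl]furan-2(5H)-one | O=C1O[C@H](/C=C(\CC/C=C(\CC=O)CO[Si](c2ccccc2)(c2ccccc2)C(C)(C)C)CO[Si](c2ccccc2)(c2ccccc2)C(C)(C)C)C=C1CBr | intermediate
23 | allylchromium dichloride of 22 (CrCl2 on C13 of the butenolide, trivalent chromium) | O=C1O[C@H](/C=C(\CC/C=C(\CC=O)CO[Si](c2ccccc2)(c2ccccc2)C(C)(C)C)CO[Si](c2ccccc2)(c2ccccc2)C(C)(C)C)C=C1C[Cr](Cl)Cl | intermediate (not isolated)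
24 | (3aR,4S,6E,10E,11aR)-4-hydroxy-6,10-bis[(TBDPS-oxy)methyl]-3-methylene-3a,4,5,8,9,11a-hexahydrocyclodeca[b]furan-2(3H)-one (8α-hydroxy-6α,12-olide) | C=C1C(=O)O[C@@H]2/C=C(/CO[Si](c3ccccc3)(c3ccccc3)C(C)(C)C)CC/C=C(/CO[Si](c3ccccc3)(c3ccccc3)C(C)(C)C)C[C@H](O)[C@@H]12 | intermediate
25 | angelic acid, (Z)-2-methylbut-2-enoic acid | OC(=O)/C(C)=C\C | starting material
26 | (3aR,4R,6E,10E,11aR)-6,10-bis[(TBDPS-oxy)methyl]-3-methylene-2-oxo-2,3,3a,4,5,8,9,11a-octahydrocyclodeca[b]furan-4-yl (Z)-2-methylbut-2-enoate | C=C1C(=O)O[C@@H]2/C=C(/CO[Si](c3ccccc3)(c3ccccc3)C(C)(C)C)CC/C=C(/CO[Si](c3ccccc3)(c3ccccc3)C(C)(C)C)C[C@@H](OC(=O)/C(C)=C\C)[C@@H]12 | intermediate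
27 | (3aR,4R,6E,10E,11aR)-6,10-bis(hydroxymethyl)-3-methylene-2-oxo-2,3,3a,4,5,8,9,11a-octahydrocyclodeca[b]furan-4-yl (Z)-2-methylbut-2-enoate | C=C1C(=O)O[C@@H]2/C=C(/CO)CC/C=C(/CO)C[C@@H](OC(=O)/C(C)=C\C)[C@@H]12 | target

**Step count and risks**

Total step count: 17. Longest linear sequence: 17 steps (building block 4 from steps 1 and 2 enters at steps 3 and 6).

Steps most likely to fail:

1. Step 15 (ring closure). Intermolecular allylation may outrun closure of the ten-membered ring, or the aldehyde face may not follow the chair model, giving a mixture of C8 epimers. The fallback changes the mechanism to a Lewis-acid-promoted allylstannane addition through an open transition state. It sets out from 21: (Bu3Sn)2 with Pd(PPh3)4 (zerovalent palladium) in THF should give (R)-5-[(1E,5E)-8-hydroxy-2,6-bis[(TBDPS-oxy)methyl]octa-1,5-dien-1-yl]-3-[(tributylstannyl)methyl]furan-2(5H)-one F1. Buffered Dess–Martin oxidation should give the corresponding 8-oxo stannane F2. BF3·OEt2 in CH2Cl2 at −78 °C under high dilution should then close the ring by SE2' addition through an antiperiplanar open transition state with no metal bridge, which places C9 between C11 and H7 and is expected to give the 8β-carbinol (3aR,4R,6E,10E,11aR)-4-hydroxy-6,10-bis[(TBDPS-oxy)methyl]-3-methylene-3a,4,5,8,9,11a-hexahydrocyclodeca[b]furan-2(3H)-one F3. Yamaguchi esterification of F3 with 25 (2,4,6-trichlorobenzoyl chloride, Et3N, then DMAP, toluene) proceeds with retention and comes back to the route at 26.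

2. Step 16 (Mitsunobu inversion). SN2 displacement at the hindered ring carbinol may be slow, so that elimination toward C9 or acylation with retention competes. The fallback separates activation from displacement. It sets out from 24: chloromethanesulfonyl chloride and pyridine in CH2Cl2 at 0 °C should give the 8α-chloromethanesulfonate of 24 F4. Displacement with caesium angelate (from 25 and Cs2CO3) and 18-crown-6 in toluene should proceed with inversion and come back to the route at 26.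

3. Step 8 (asymmetric alkynylation). Enantiofacial discrimination on the β,β-disubstituted enal may be insufficient. The fallback sets C6 by reagent-controlled ketone reduction instead. It sets out from 12: the lithium acetylide of 13 (n-BuLi, THF, −78 °C) should give the racemic carbinol rac-12-(TBS-oxy)-6,10-bis[(TBDPS-oxy)methyl]-1-(PMB-oxy)dodeca-5,9-dien-2-yn-4-ol F5. MnO2 oxidation should give the ynone (5E,9E)-12-(TBS-oxy)-6,10-bis[(TBDPS-oxy)methyl]-1-(PMB-oxy)dodeca-5,9-dien-2-yn-4-one F6. Corey–Bakshi–Shibata reduction with (R)-2-methyl-CBS-oxazaborolidine and catecholborane at −78 °C, the alkynyl group acting as the small substituent, should give the (R)-carbinol and come back to the route at 15.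

**Further compounds**

F1 | step 15 | (R)-5-[(1E,5E)-8-hydroxy-2,6-bis[(TBDPS-oxy)methyl]octa-1,5-dien-1-yl]-3-[(tributylstannyl)methyl]furan-2(5H)-one | O=C1O[C@H](/C=C(\CC/C=C(\CCO)CO[Si](c2ccccc2)(c2ccccc2)C(C)(C)C)CO[Si](c2ccccc2)(c2ccccc2)C(C)(C)C)C=C1C[Sn](CCCC)(CCCC)CCCC
F2 | step 15 | (R)-5-[(1E,5E)-2,6-bis[(TBDPS-oxy)methyl]-8-oxoocta-1,5-dien-1-yl]-3-[(tributylstannyl)methyl]furan-2(5H)-one | O=C1O[C@H](/C=C(\CC/C=C(\CC=O)CO[Si](c2ccccc2)(c2ccccc2)C(C)(C)C)CO[Si](c2ccccc2)(c2ccccc2)C(C)(C)C)C=C1C[Sn](CCCC)(CCCC)CCCC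
F3 | step 15 | (3aR,4R,6E,10E,11aR)-4-hydroxy-6,10-bis[(TBDPS-oxy)methyl]-3-methylene-3a,4,5,8,9,11a-hexahydrocyclodeca[b]furan-2(3H)-one | C=C1C(=O)O[C@@H]2/C=C(/CO[Si](c3ccccc3)(c3ccccc3)C(C)(C)C)CC/C=C(/CO[Si](c3ccccc3)(c3ccccc3)C(C)(C)C)C[C@@H](O)[C@@H]12
F4 | step 16 | (3aS,4S,6E,10E,11aR)-6,10-bis[(TBDPS-oxy)methyl]-3-methylene-2-oxo-2,3,3a,4,5,8,9,11a-octahydrocyclodeca[b]furan-4-yl chloromethanesulfonate | C=C1C(=O)O[C@@H]2/C=C(/CO[Si](c3ccccc3)(c3ccccc3)C(C)(C)C)CC/C=C(/CO[Si](c3ccccc3)(c3ccccc3)C(C)(C)C)C[C@H](OS(=O)(=O)CCl)[C@@H]12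
F5 | step 8 | rac-(5E,9E)-12-(TBS-oxy)-6,10-bis[(TBDPS-oxy)methyl]-1-(PMB-oxy)dodeca-5,9-dien-2-yn-4-ol | OC(C#CCOCc1ccc(OC)cc1)/C=C(\CC/C=C(\CCO[Si](C)(C)C(C)(C)C)CO[Si](c1ccccc1)(c1ccccc1)C(C)(C)C)CO[Si](c1ccccc1)(c1ccccc1)C(C)(C)C
F6 | step 8 | (5E,9E)-12-(TBS-oxy)-6,10-bis[(TBDPS-oxy)methyl]-1-(PMB-oxy)dodeca-5,9-dien-2-yn-4-one | O=C(C#CCOCc1ccc(OC)cc1)/C=C(\CC/C=C(\CCO[Si](C)(C)C(C)(C)C)CO[Si](c1ccccc1)(c1ccccc1)C(C)(C)C)CO[Si](c1ccccc1)(c1ccccc1)C(C)(C)C
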